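The tetrahydropyran (O1, C2 with the 4-hydroxyphenyl group, C3, C4 with the chalcone ring, C5, C6 with the arylethyl chain) is read as a δ-lactone in disguise: O1–C6–C5 is the enolate of a 4-arylbutan-2-one and C2–C3–C4 a β-aryl acryloyl unit. A chiral N-heterocyclic carbene unites a cinnamoyl fluoride and a silyl enol ether by Michael addition (C4–C5) and O-acylation (O1–C2) in one operation, closing the ring and setting C4. Both precursors are acyclic and contain no pyran. C6 follows by face-selective hydrogenation, the axial C2 aryl group by arylzinc addition to the derived oxocarbenium ion; Friedel–Crafts cinnamoylation and deprotection complete the chalcone.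

Key step: step 7

Remark: the sense of induction of the chiral triazolylidene in step 7 is assigned by analogy with related acyl azolium annulations; the antipode of the precatalyst that gives (4S)-10 is the one used.

Step 1
Reactants: 1 2,4,6-trimethoxybenzaldehyde
Product: 2 2,6-dihydroxy-4-methoxybenzaldehyde
Conditions: AlCl3 (4 equiv), CH2Cl2, 0 °C → reflux; aq. HCl work-up
Reagents that add atoms: none
Why: Chelation-controlled Lewis-acid demethylation of aryl methyl ethers: AlCl3 held by the formyl oxygen activates only the two ortho methoxy groups toward chloride attack, so the para methoxy group of the target is kept.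

Step 2
Reactants: 2 2,6-dihydroxy-4-methoxybenzaldehyde
Product: 3 2,6-bis(benzyloxy)-4-methoxybenzaldehyde
Conditions: BnBr (2.3 equiv), K2CO3, DMF, 60 °C
Reagents that add atoms: benzyl bromide BrCc1ccccc1
Why: Williamson ether synthesis of the two phenoxides with benzyl bromide, chosen because benzyl ethers keep the ring nucleophilic for the later Friedel–Crafts step and are cleaved without hydrogenation.

Step 3
Reactants: 3 2,6-bis(benzyloxy)-4-methoxybenzaldehyde
Product: 4 (E)-3-[2,6-bis(benzyloxy)-4-methoxyphenyl]prop-2-enoic acid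
Conditions: CH2(CO2H)2, pyridine, piperidine (cat.), 90 °C
Reagents that add atoms: malonic acid OC(=O)CC(=O)O
Why: Knoevenagel–Doebner condensation with decarboxylation, which gives the (E)-cinnamic acid from a 2,6-disubstituted benzaldehyde under thermodynamic control.

Step 4
Reactants: 4 (E)-3-[2,6-bis(benzyloxy)-4-methoxyphenyl]prop-2-enoic acid
Product: 5 (E)-3-[2,6-bis(benzyloxy)-4-methoxyphenyl]prop-2-enoyl fluoride
Conditions: cyanuric fluoride, pyridine, CH2Cl2, 0 °C → rt
Reagents that add atoms: cyanuric fluoride Fc1nc(F)nc(F)n1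
Why: Deoxyfluorination of the carboxylic acid with cyanuric fluoride (acyl fluoride formation), which leaves the benzyl ethers and the E-alkene untouched.

Step 5
Reactants: 6 4-(4-hydroxyphenyl)butan-2-one
Product: 7 4-[4-(benzyloxy)phenyl]butan-2-one
Conditions: BnBr, K2CO3, acetone, reflux
Reagents that add atoms: benzyl bromide BrCc1ccccc1
Why: Williamson ether synthesis of the phenol, which gives a protecting group stable to amide bases, fluoride, hydride and Lewis acids.

Step 6
Reactants: 7 4-[4-(benzyloxy)phenyl]butan-2-one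
Product: 9 {4-[4-(benzyloxy)phenyl]but-1-en-2-yl}oxy(trimethyl)silane, via lithium enolate 8 (not isolated)
Conditions: LiN(i-Pr)2 (1.1 equiv), THF, −78 °C; Me3SiCl, −78 °C → rt; non-aqueous work-up, used crude
Reagents that add atoms: chlorotrimethylsilane C[Si](C)(C)Cl
Why: Kinetic enolisation and O-silylation: the hindered amide base removes a methyl proton at −78 °C, so the terminal enolate is trapped as the less substituted silyl enol ether.

Step 7
Reactants: 5 (E)-3-[2,6-bis(benzyloxy)-4-methoxyphenyl]prop-2-enoyl fluoride; 9 {4-[4-(benzyloxy)phenyl]but-1-en-2-yl}oxy(trimethyl)silane (1.5 equiv)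
Product: 10 (4S)-4-[2,6-bis(benzyloxy)-4-methoxyphenyl]-6-{2-[4-(benzyloxy)phenyl]ethyl}-3,4-dihydro-2H-pyran-2-one
Conditions: aminoindanol-derived N-mesityl triazolium chloride (one antipode, 10 mol %), KN(SiMe3)2 (10 mol %), THF, −20 °C → rt
Reagents that add atoms: none
Why: The carbene adds to 5 and expels fluoride to give an α,β-unsaturated acyl azolium, fluoride desilylates 9 to the terminal enolate (Me3SiF is lost), the enolate carbon C5 attacks the β-carbon C4 (directly, or by 1,2-addition followed by a [3,3] shift), and after proton transfer the ketone enolate oxygen O1 acylates at C2 and releases the carbene. The closest known reaction type is the carbene-catalysed formal [3+3] annulation of α,β-unsaturated acyl fluorides with silyl enol ethers to 3,4-dihydropyran-2-ones. The single ring closes by 6-exo-trig lactonisation of the enolate oxygen onto the acyl azolium carbon. C4 is the only new stereocentre and is set by the catalyst: the indane backbone and the N-mesityl group shield one face of the extended acyl azolium, so that C5 arrives on the open face. The step needs C-attack at C4 instead of simple O-acylation and a regiochemically fixed enolate; the first is secured because any enol ester formed is re-ionised by the carbene and returns to the cycle, the second by the kinetic silyl enol ether and the absence of a stoichiometric base. The two ortho benzyloxy groups slow the conjugate addition but should not block it, since the aryl ring twists out of the enoyl plane.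

Step 8
Reactants: 10 (4S)-4-[2,6-bis(benzyloxy)-4-methoxyphenyl]-6-{2-[4-(benzyloxy)phenyl]ethyl}-3,4-dihydro-2H-pyran-2-one
Product: 11 (4R,6S)-4-[2,6-bis(benzyloxy)-4-methoxyphenyl]-6-{2-[4-(benzyloxy)phenyl]ethyl}tetrahydro-2H-pyran-2-one
Conditions: H2 (1 atm), Rh on Al2O3 (5 wt %), EtOAc, rt
Reagents that add atoms: none
Why: Heterogeneous catalytic hydrogenation: H2 is delivered to the enol lactone double bond from the face opposite the C4 aryl group, so the C6 side chain ends up cis to it (6S), and Rh on Al2O3 at 1 atm should not hydrogenolyse the benzyl ethers.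

Step 9
Reactants: 11 (4R,6S)-4-[2,6-bis(benzyloxy)-4-methoxyphenyl]-6-{2-[4-(benzyloxy)phenyl]ethyl}tetrahydro-2H-pyran-2-one
Product: 13 (4R,6S)-4-[2,6-bis(benzyloxy)-4-methoxyphenyl]-6-{2-[4-(benzyloxy)phenyl]ethyl}tetrahydro-2H-pyran-2-yl acetate (mixture of C2 epimers), via aluminium hemiacetal 12 (not isolated)
Conditions: i-Bu2AlH (1.2 equiv), CH2Cl2, −78 °C; then pyridine, DMAP, Ac2O, −78 → −20 °C
Reagents that add atoms: acetic anhydride CC(=O)OC(C)=O
Why: Reductive acetylation of a lactone: i-Bu2AlH adds once at −78 °C and the stable aluminium hemiacetal is acetylated in situ, which gives the α-acetoxy ether without ring opening; the new acetal centre is of no consequence because it is ionised in step 11.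

Step 10
Reactants: 14 4-iodophenol
Product: 15 4-iodophenyl 2,2-dimethylpropanoate
Conditions: t-BuCOCl, Et3N, DMAP (cat.), CH2Cl2, 0 °C → rt
Reagents that add atoms: pivaloyl chloride CC(C)(C)C(Cl)=O
Why: Acylation of the phenol with an acid chloride (esterification); the pivalate tolerates the magnesium and zinc reagents of step 11 and makes the aryl group electron-poor.

Step 11
Reactants: 13 (4R,6S)-4-[2,6-bis(benzyloxy)-4-methoxyphenyl]-6-{2-[4-(benzyloxy)phenyl]ethyl}tetrahydro-2H-pyran-2-yl acetate; 15 4-iodophenyl 2,2-dimethylpropanoate (3 equiv)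
Product: 18 4-[(2R,4R,6S)-4-[2,6-bis(benzyloxy)-4-methoxyphenyl]-6-{2-[4-(benzyloxy)phenyl]ethyl}tetrahydro-2H-pyran-2-yl]phenyl 2,2-dimethylpropanoate, via arylmagnesium chloride 16 (not isolated), via diarylzinc 17 (not isolated)
Conditions: 15, i-PrMgCl·LiCl, THF, −20 °C; ZnBr2 (0.5 equiv per Mg), −20 → 0 °C; then 13, Me3SiOTf (1.2 equiv), CH2Cl2, −78 → −30 °C
Reagents that add atoms: none
Why: Iodine–magnesium exchange and transmetalation give a diarylzinc that adds to the oxocarbenium ion released from 13 by Me3SiOTf (C-glycosylation-type substitution of an α-acetoxy ether); axial attack on the half-chair that keeps the C4 and C6 substituents pseudoequatorial (stereoelectronic control through a chair-like transition state) places the aryl group trans to both (2R), and the pivalate keeps the new benzylic ether from ionising.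

Step 12
Reactants: 18 4-[(2R,4R,6S)-4-[2,6-bis(benzyloxy)-4-methoxyphenyl]-6-{2-[4-(benzyloxy)phenyl]ethyl}tetrahydro-2H-pyran-2-yl]phenyl 2,2-dimethylpropanoate; 19 (E)-3-(4-acetoxyphenyl)prop-2-enoic acid
Product: 21 4-[(2R,4R,6S)-4-{3-[(E)-3-(4-acetoxyphenyl)prop-2-enoyl]-2,6-bis(benzyloxy)-4-methoxyphenyl}-6-{2-[4-(benzyloxy)phenyl]ethyl}tetrahydro-2H-pyran-2-yl]phenyl 2,2-dimethylpropanoate, via acid chloride 20 (not isolated)
Conditions: 19, (COCl)2, DMF (cat.), CH2Cl2, 0 °C → rt, evaporate; then 18, SnCl4 (1.2 equiv), CH2Cl2, −40 → −10 °C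
Reagents that add atoms: none
Why: Friedel–Crafts acylation: the acid chloride–SnCl4 complex attacks the only strongly activated ring, at either of its two equivalent free positions (ortho to benzyloxy and methoxy), while the ester-bearing and mono-alkoxy rings stay unreactive and the C2 ether, deactivated by the pivalate, does not ionise.

Step 13
Reactants: 21 4-[(2R,4R,6S)-4-{3-[(E)-3-(4-acetoxyphenyl)prop-2-enoyl]-2,6-bis(benzyloxy)-4-methoxyphenyl}-6-{2-[4-(benzyloxy)phenyl]ethyl}tetrahydro-2H-pyran-2-yl]phenyl 2,2-dimethylpropanoate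
Product: 22 4-[(2R,4R,6S)-4-{3-[(E)-3-(4-acetoxyphenyl)prop-2-enoyl]-2,6-dihydroxy-4-methoxyphenyl}-6-[2-(4-hydroxyphenyl)ethyl]tetrahydro-2H-pyran-2-yl]phenyl 2,2-dimethylpropanoate
Conditions: BCl3 (excess), C6HMe5 (10 equiv), CH2Cl2, −78 °C; MeOH then water quench
Reagents that add atoms: none
Why: Lewis-acid cleavage of aryl benzyl ethers with BCl3, pentamethylbenzene trapping the benzyl cations before they alkylate the electron-rich rings; at −78 °C the enone, the two esters, the methyl ether and the deactivated C2 benzylic ether are expected to survive, and no stereocentre is touched.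

Step 14
Reactants: 22 4-[(2R,4R,6S)-4-{3-[(E)-3-(4-acetoxyphenyl)prop-2-enoyl]-2,6-dihydroxy-4-methoxyphenyl}-6-[2-(4-hydroxyphenyl)ethyl]tetrahydro-2H-pyran-2-yl]phenyl 2,2-dimethylpropanoate
Product: 23 (E)-1-{2,4-dihydroxy-3-[(2R,4R,6S)-2-(4-hydroxyphenyl)-6-[2-(4-hydroxyphenyl)ethyl]tetrahydro-2H-pyran-4-yl]-6-methoxyphenyl}-3-(4-hydroxyphenyl)prop-2-en-1-one
Conditions: K2CO3, MeOH–THF, 0 °C → rt; pH 7 buffer work-up
Reagents that add atoms: none
Why: Base-mediated transesterification (methanolysis) of the two aryl esters under conditions chosen to be too mild to open the 2,6-trans benzylic ether through a quinone methide or to close the 2'-hydroxychalcone to a flavanone.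

Compound list
1 | 2,4,6-trimethoxybenzaldehyde | COc1cc(OC)c(C=O)c(OC)c1 | starting material
2 | 2,6-dihydroxy-4-methoxybenzaldehyde | COc1cc(O)c(C=O)c(O)c1 | intermediate
3 | 2,6-bis(benzyloxy)-4-methoxybenzaldehyde | COc1cc(OCc2ccccc2)c(C=O)c(OCc2ccccc2)c1 | intermediate
4 | (E)-3-[2,6-bis(benzyloxy)-4-methoxyphenyl]prop-2-enoic acid | COc1cc(OCc2ccccc2)c(/C=C/C(=O)O)c(OCc2ccccc2)c1 | intermediate
5 | (E)-3-[2,6-bis(benzyloxy)-4-methoxyphenyl]prop-2-enoyl fluoride | COc1cc(OCc2ccccc2)c(/C=C/C(F)=O)c(OCc2ccccc2)c1 | intermediate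
6 | 4-(4-hydroxyphenyl)butan-2-one (raspberry ketone) | CC(=O)CCc1ccc(O)cc1 | starting material
7 | 4-[4-(benzyloxy)phenyl]butan-2-one | CC(=O)CCc1ccc(OCc2ccccc2)cc1 | intermediate
8 | lithium 4-[4-(benzyloxy)phenyl]but-1-en-2-olate | [Li]OC(=C)CCc1ccc(OCc2ccccc2)cc1 | intermediate
9 | {4-[4-(benzyloxy)phenyl]but-1-en-2-yl}oxy(trimethyl)silane | C=C(CCc1ccc(OCc2ccccc2)cc1)O[Si](C)(C)C | intermediate
10 | (4S)-4-[2,6-bis(benzyloxy)-4-methoxyphenyl]-6-{2-[4-(benzyloxy)phenyl]ethyl}-3,4-dihydro-2H-pyran-2-one | COc1cc(OCc2ccccc2)c([C@@H]2C=C(CCc3ccc(OCc4ccccc4)cc3)OC(=O)C2)c(OCc2ccccc2)c1 | intermediate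
11 | (4R,6S)-4-[2,6-bis(benzyloxy)-4-methoxyphenyl]-6-{2-[4-(benzyloxy)phenyl]ethyl}tetrahydro-2H-pyran-2-one | COc1cc(OCc2ccccc2)c([C@@H]2C[C@H](CCc3ccc(OCc4ccccc4)cc3)OC(=O)C2)c(OCc2ccccc2)c1 | intermediate
12 | diisobutylaluminium (4R,6S)-4-[2,6-bis(benzyloxy)-4-methoxyphenyl]-6-{2-[4-(benzyloxy)phenyl]ethyl}tetrahydro-2H-pyran-2-olate (aluminium hemiacetal) | COc1cc(OCc2ccccc2)c([C@@H]2C[C@H](CCc3ccc(OCc4ccccc4)cc3)OC(O[Al](CC(C)C)CC(C)C)C2)c(OCc2ccccc2)c1 | intermediate
13 | (4R,6S)-4-[2,6-bis(benzyloxy)-4-methoxyphenyl]-6-{2-[4-(benzyloxy)phenyl]ethyl}tetrahydro-2H-pyran-2-yl acetate (C2 epimers) | COc1cc(OCc2ccccc2)c([C@@H]2C[C@H](CCc3ccc(OCc4ccccc4)cc3)OC(OC(C)=O)C2)c(OCc2ccccc2)c1 | intermediate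
14 | 4-iodophenol | Oc1ccc(I)cc1 | starting material
15 | 4-iodophenyl 2,2-dimethylpropanoate | CC(C)(C)C(=O)Oc1ccc(I)cc1 | intermediate
16 | [4-(pivaloyloxy)phenyl]magnesium chloride (LiCl complex) | CC(C)(C)C(=O)Oc1ccc([Mg]Cl)cc1 | intermediate
17 | bis[4-(pivaloyloxy)phenyl]zinc | CC(C)(C)C(=O)Oc1ccc([Zn]c2ccc(OC(=O)C(C)(C)C)cc2)cc1 | intermediate
18 | 4-[(2R,4R,6S)-4-[2,6-bis(benzyloxy)-4-methoxyphenyl]-6-{2-[4-(benzyloxy)phenyl]ethyl}tetrahydro-2H-pyran-2-yl]phenyl 2,2-dimethylpropanoate | COc1cc(OCc2ccccc2)c([C@@H]2C[C@H](CCc3ccc(OCc4ccccc4)cc3)O[C@@H](c3ccc(OC(=O)C(C)(C)C)cc3)C2)c(OCc2ccccc2)c1 | intermediate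
19 | (E)-3-(4-acetoxyphenyl)prop-2-enoic acid | CC(=O)Oc1ccc(/C=C/C(=O)O)cc1 | starting material
20 | (E)-3-(4-acetoxyphenyl)prop-2-enoyl chloride | CC(=O)Oc1ccc(/C=C/C(Cl)=O)cc1 | intermediate
21 | 4-[(2R,4R,6S)-4-{3-[(E)-3-(4-acetoxyphenyl)prop-2-enoyl]-2,6-bis(benzyloxy)-4-methoxyphenyl}-6-{2-[4-(benzyloxy)phenyl]ethyl}tetrahydro-2H-pyran-2-yl]phenyl 2,2-dimethylpropanoate | COc1cc(OCc2ccccc2)c([C@@H]2C[C@H](CCc3ccc(OCc4ccccc4)cc3)O[C@@H](c3ccc(OC(=O)C(C)(C)C)cc3)C2)c(OCc2ccccc2)c1C(=O)/C=C/c1ccc(OC(C)=O)cc1 | intermediate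
22 | 4-[(2R,4R,6S)-4-{3-[(E)-3-(4-acetoxyphenyl)prop-2-enoyl]-2,6-dihydroxy-4-methoxyphenyl}-6-[2-(4-hydroxyphenyl)ethyl]tetrahydro-2H-pyran-2-yl]phenyl 2,2-dimethylpropanoate | COc1cc(O)c([C@@H]2C[C@H](CCc3ccc(O)cc3)O[C@@H](c3ccc(OC(=O)C(C)(C)C)cc3)C2)c(O)c1C(=O)/C=C/c1ccc(OC(C)=O)cc1 | intermediate
23 | (E)-1-{2,4-dihydroxy-3-[(2R,4R,6S)-2-(4-hydroxyphenyl)-6-[2-(4-hydroxyphenyl)ethyl]tetrahydro-2H-pyran-4-yl]-6-methoxyphenyl}-3-(4-hydroxyphenyl)prop-2-en-1-one | COc1cc(O)c([C@@H]2C[C@H](CCc3ccc(O)cc3)O[C@@H](c3ccc(O)cc3)C2)c(O)c1C(=O)/C=C/c1ccc(O)cc1 | target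

Total step count: 14. Longest linear sequence: 11 steps (steps 1–4, 7–9, 11–14). Steps 5–6 and step 10 are side branches.

Steps most likely to fail

Step 7. The conjugate addition to the hindered, electron-rich acyl azolium may be slow. O-acylation, equilibration of the enolate to its internal regioisomer and an unselective background pathway would then erode yield and enantiomeric purity. The fallback sets out from 3 and 9 and comes back at 10; it forms C4–C5 under iminium activation and closes O1–C2 afterwards. Wittig olefination of 3 with Ph3P=CHCHO (toluene, 80 °C) should give (E)-3-[2,6-bis(benzyloxy)-4-methoxyphenyl]prop-2-enal F1. Mukaiyama–Michael addition of 9 to F1 under the second-generation MacMillan imidazolidinone (2,4-dinitrobenzoic acid salt, 20 mol %, t-BuOH–i-PrOH, −20 °C, antipode chosen for the 3S product) should give (3S)-3-[2,6-bis(benzyloxy)-4-methoxyphenyl]-7-[4-(benzyloxy)phenyl]-5-oxoheptanal F2. Pinnick oxidation (NaClO2, NaH2PO4, 2-methylbut-2-ene, t-BuOH–water) should give (3R)-3-[2,6-bis(benzyloxy)-4-methoxyphenyl]-7-[4-(benzyloxy)phenyl]-5-oxoheptanoic acid F3. Cyclodehydration of F3 (Ac2O, NaOAc, 100 °C) should give the enol lactone 10.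

Step 11. The free oxocarbenium ion may be captured by the electron-rich trialkoxyaryl ring of a second molecule (Friedel–Crafts self-condensation) or by a benzyloxy oxygen faster than by the arylzinc reagent, and a late, loosely organised transition state may erode the axial preference. The fallback sets out from 11 and comes back at 18. Reduction of 11 with i-Bu2AlH (CH2Cl2, −78 °C, aqueous work-up) should give the lactol (4R,6S)-4-[2,6-bis(benzyloxy)-4-methoxyphenyl]-6-{2-[4-(benzyloxy)phenyl]ethyl}tetrahydro-2H-pyran-2-ol F4. Exchange with PhSO2H and CaCl2 (CH2Cl2, rt) should give the anomeric sulfone (4R,6S)-4-[2,6-bis(benzyloxy)-4-methoxyphenyl]-6-{2-[4-(benzyloxy)phenyl]ethyl}-2-(phenylsulfonyl)tetrahydro-2H-pyran F5. Substitution of F5 with the diarylzinc 17 and added ZnBr2 (THF, rt) should give 18; here ionisation takes place only within the zinc complex that also delivers the aryl group, with no external strong Lewis acid.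

Step 12. The nucleophilic ring may add to the cinnamoyl double bond (conjugate hydroarylation), SnCl4 may remove the ortho benzyl group and trigger flavanone closure, or acylation at the crowded position may simply be slow. The fallback sets out from 18 and comes back at 21, building the enone in two stages from a small acyl group. Friedel–Crafts acetylation (AcCl, SnCl4, CH2Cl2, −40 °C) should give 4-[(2R,4R,6S)-4-[3-acetyl-2,6-bis(benzyloxy)-4-methoxyphenyl]-6-{2-[4-(benzyloxy)phenyl]ethyl}tetrahydro-2H-pyran-2-yl]phenyl 2,2-dimethylpropanoate F6. Boron aldol addition (Bu2BOTf, i-Pr2NEt, CH2Cl2, −78 °C) to commercial 4-acetoxybenzaldehyde, which tolerates the aryl esters, should give the β-hydroxy ketone 4-[(2R,4R,6S)-4-{3-[3-(4-acetoxyphenyl)-3-hydroxypropanoyl]-2,6-bis(benzyloxy)-4-methoxyphenyl}-6-{2-[4-(benzyloxy)phenyl]ethyl}tetrahydro-2H-pyran-2-yl]phenyl 2,2-dimethylpropanoate F7 as a mixture of carbinol epimers. Dehydration of F7 (MsCl, Et3N, then DBU, CH2Cl2, 0 °C) should give the (E)-enone 21.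

Further compounds
F1 | step 7 | (E)-3-[2,6-bis(benzyloxy)-4-methoxyphenyl]prop-2-enal | COc1cc(OCc2ccccc2)c(/C=C/C=O)c(OCc2ccccc2)c1
F2 | step 7 | (3S)-3-[2,6-bis(benzyloxy)-4-methoxyphenyl]-7-[4-(benzyloxy)phenyl]-5-oxoheptanal | COc1cc(OCc2ccccc2)c([C@@H](CC=O)CC(=O)CCc2ccc(OCc3ccccc3)cc2)c(OCc2ccccc2)c1
F3 | step 7 | (3R)-3-[2,6-bis(benzyloxy)-4-methoxyphenyl]-7-[4-(benzyloxy)phenyl]-5-oxoheptanoic acid | COc1cc(OCc2ccccc2)c([C@@H](CC(=O)O)CC(=O)CCc2ccc(OCc3ccccc3)cc2)c(OCc2ccccc2)c1
F4 | step 11 | (4R,6S)-4-[2,6-bis(benzyloxy)-4-methoxyphenyl]-6-{2-[4-(benzyloxy)phenyl]ethyl}tetrahydro-2H-pyran-2-ol | COc1cc(OCc2ccccc2)c([C@@H]2C[C@H](CCc3ccc(OCc4ccccc4)cc3)OC(O)C2)c(OCc2ccccc2)c1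
F5 | step 11 | (4R,6S)-4-[2,6-bis(benzyloxy)-4-methoxyphenyl]-6-{2-[4-(benzyloxy)phenyl]ethyl}-2-(phenylsulfonyl)tetrahydro-2H-pyran | COc1cc(OCc2ccccc2)c([C@@H]2C[C@H](CCc3ccc(OCc4ccccc4)cc3)OC(S(=O)(=O)c3ccccc3)C2)c(OCc2ccccc2)c1
F6 | step 12 | 4-[(2R,4R,6S)-4-[3-acetyl-2,6-bis(benzyloxy)-4-methoxyphenyl]-6-{2-[4-(benzyloxy)phenyl]ethyl}tetrahydro-2H-pyran-2-yl]phenyl 2,2-dimethylpropanoate | COc1cc(OCc2ccccc2)c([C@@H]2C[C@H](CCc3ccc(OCc4ccccc4)cc3)O[C@@H](c3ccc(OC(=O)C(C)(C)C)cc3)C2)c(OCc2ccccc2)c1C(C)=O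
F7 | step 12 | 4-[(2R,4R,6S)-4-{3-[3-(4-acetoxyphenyl)-3-hydroxypropanoyl]-2,6-bis(benzyloxy)-4-methoxyphenyl}-6-{2-[4-(benzyloxy)phenyl]ethyl}tetrahydro-2H-pyran-2-yl]phenyl 2,2-dimethylpropanoate | COc1cc(OCc2ccccc2)c([C@@H]2C[C@H](CCc3ccc(OCc4ccccc4)cc3)O[C@@H](c3ccc(OC(=O)C(C)(C)C)cc3)C2)c(OCc2ccccc2)c1C(=O)CC(O)c1ccc(OC(C)=O)cc1
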